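## Retrosynthetic overview

- **Feature:** in the 2-oxaspiro[4.5]deca-6,9-dien-8-one core, spiro carbon C5 and its neighbour C1 are the para ring carbon and the exocyclic carbon of the para-quinone methide of a guaiacylglycerol β-aryl ether. O2–C3–C4 is the O–C–C unit of an aryl vinyl epoxide.
- **Key disconnection:** O2–C1 and C4–C5 are cut together, which is a Pd(0)-catalysed zwitterionic (3+2) spiroannulation. The tetrahydrofuran is the only ring built, because the dienone ring is the dearomatised guaiacyl ring.
- **After the key step:** the C4 vinyl group serves as a masked CH2OH (dihydroxylation, glycol cleavage, reduction), and three TBS ethers are removed last.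
- **Quinone methide:** Evans syn aldol of TBS-vanillin with a eugenol-derived aryloxyacetyl imide (sets C1′), then reduction, γ-silylation, α-acetylation and fluoride-triggered 1,6-elimination.
- **Epoxide:** the same TBS-vanillin, by allylphosphonate olefination and Shi epoxidation of the (E)-diene (sets C3 and, by net retention, C4).

Key step: step 13

Assumption: locants follow the spirodienone numbering (C1 side-chain carbon, O2, C3 aryl carbon, C4, C5 spiro, C7 OMe carbon, C8 C=O), and C1′ is the side-chain carbon bearing the aryloxy group. The quinone methide is used as its E/Z mixture, since both isomers converge on the same phenolate after the oxygen addition.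

## Route

Step 1
Reactants: 1 vanillin
Product: 2 4-(tert-butyldimethylsilyloxy)-3-methoxybenzaldehyde (TBS-vanillin)
Conditions: TBSCl, imidazole, CH2Cl2, rt
Reagents that add atoms: tert-butyldimethylsilyl chloride, CC(C)(C)[Si](C)(C)Cl
Why: Imidazole-promoted silylation of a phenol masks the acidic OH for the carbanion, boron enolate and palladium steps, and the aryl silyl ether later serves as the fluoride trigger.

Step 2
Reactants: 2 TBS-vanillin
Product: 3 (E)-1-[4-(tert-butyldimethylsilyloxy)-3-methoxyphenyl]buta-1,3-diene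
Conditions: diethyl allylphosphonate, n-BuLi, THF, −78 °C; then 2, HMPA, −78 °C to rt
Reagents that add atoms: diethyl allylphosphonate, C=CCP(=O)(OCC)OCC
Why: In this Horner–Wadsworth–Emmons olefination the lithiated allylphosphonate reacts at its α-carbon in the presence of HMPA and eliminates to the terminal (E)-1,3-diene, and no stereocentre is formed.

Step 3
Reactants: 3 (E)-aryl diene
Product: 4 (2R,3R)-2-[4-(tert-butyldimethylsilyloxy)-3-methoxyphenyl]-3-vinyloxirane (trans)
Conditions: D-fructose-derived Shi ketone (30 mol %), Oxone, K2CO3, Bu4NHSO4 (cat.), Na2B4O7/Na2EDTA buffer (pH 10.5), MeCN–dimethoxymethane, −10 to 0 °C; Et3N-deactivated silica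
Reagents that add atoms: Oxone (potassium peroxymonosulfate), [K+].[O-]S(=O)(=O)OO
Why: In this Shi asymmetric epoxidation of a conjugated diene, the dioxirane should attack the electron-rich trans-disubstituted styrenyl alkene through the spiro transition state rather than the terminal vinyl group, giving the (R,R)-epoxide as with trans-β-methylstyrene, which sets C3 and the allylic centre that becomes C4, while the basic buffer protects the acid-labile product.

Step 4
Reactants: 5 eugenol, 6 ethyl bromoacetate
Product: 7 ethyl 2-(4-allyl-2-methoxyphenoxy)acetate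
Conditions: K2CO3, acetone, reflux
Reagents that add atoms: none
Why: This is a Williamson ether synthesis of a phenolate with an activated primary bromide.

Step 5
Reactants: 7 allyl ester
Product: 10 2-[4-(3-hydroxypropyl)-2-methoxyphenoxy]acetic acid, via B-alkyl-9-BBN adduct 8 (not isolated), via hydroxy ester 9 (not isolated)
Conditions: 9-BBN, THF, 0 °C to rt; then 3 M NaOH, 30 % H2O2, 0 °C to rt; 1 M HCl to pH 3
Reagents that add atoms: hydrogen peroxide, OO; sodium hydroxide, [Na+].[OH-]
Why: Anti-Markovnikov hydroboration with 9-BBN tolerates the ester, alkaline peroxide oxidises the C–B bond, and the excess hydroxide saponifies the activated aryloxyacetate in the same operation, so the acid can be freed from neutral by-products by acid–base extraction.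

Step 6
Reactants: 10 hydroxy acid
Product: 12 2-{4-[3-(tert-butyldimethylsilyloxy)propyl]-2-methoxyphenoxy}acetic acid, via silyl ester 11 (not isolated)
Conditions: TBSCl (2.5 equiv), imidazole, DMF, rt; then K2CO3, MeOH–H2O, rt; 1 M HCl to pH 4
Reagents that add atoms: tert-butyldimethylsilyl chloride, CC(C)(C)[Si](C)(C)Cl
Why: Exhaustive silylation followed by carbonate hydrolysis of the much more labile silyl ester leaves only the primary TBS ether.

Step 7
Reactants: 12 silyloxy acid, 13 (R)-4-benzyl-1,3-oxazolidin-2-one
Product: 15 (R)-4-benzyl-3-(2-{4-[3-(tert-butyldimethylsilyloxy)propyl]-2-methoxyphenoxy}acetyl)-1,3-oxazolidin-2-one, via mixed pivalic anhydride 14 (not isolated)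
Conditions: PivCl, Et3N, THF, −20 °C; then 13, LiCl, −20 °C to rt
Reagents that add atoms: none
Why: In this mixed-anhydride N-acylation, the lithium-activated auxiliary attacks the unhindered aryloxyacetyl carbonyl rather than the pivaloyl carbonyl.

Step 8
Reactants: 15 aryloxyacetyl imide, 2 TBS-vanillin
Product: 17 (4R)-4-benzyl-3-[(2R,3S)-3-[4-(tert-butyldimethylsilyloxy)-3-methoxyphenyl]-2-{4-[3-(tert-butyldimethylsilyloxy)propyl]-2-methoxyphenoxy}-3-hydroxypropanoyl]-1,3-oxazolidin-2-one, via (Z)-dibutylboron enolate 16 (not isolated)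
Conditions: Bu2BOTf, i-Pr2NEt, CH2Cl2, −78 to 0 °C; 2, −78 to 0 °C; pH 7 buffer, MeOH, 30 % H2O2, 0 °C
Reagents that add atoms: none
Why: In this Evans syn aldol reaction the (Z)-boron enolate reacts through a Zimmerman–Traxler chair on the face not shielded by the benzyl group of the (R)-auxiliary, giving the (2R,3S) syn adduct; C2 becomes C1′ of the target and the carbinol centre is erased later.

Step 9
Reactants: 17 syn aldol adduct
Product: 18 (1S,2S)-1-[4-(tert-butyldimethylsilyloxy)-3-methoxyphenyl]-2-{4-[3-(tert-butyldimethylsilyloxy)propyl]-2-methoxyphenoxy}propane-1,3-diol (threo)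
Conditions: LiBH4, H2O (1 equiv), Et2O–THF, 0 °C
Reagents that add atoms: none
Why: Borohydride attacks the exocyclic imide carbonyl and removes the auxiliary reductively, without epimerisation at the α-aryloxy centre and without touching the silyl ethers.

Step 10
Reactants: 18 threo diol
Product: 19 (1S,2S)-3-(tert-butyldimethylsilyloxy)-1-[4-(tert-butyldimethylsilyloxy)-3-methoxyphenyl]-2-{4-[3-(tert-butyldimethylsilyloxy)propyl]-2-methoxyphenoxy}propan-1-ol
Conditions: TBSCl (1.05 equiv), imidazole, CH2Cl2, 0 °C
Reagents that add atoms: tert-butyldimethylsilyl chloride, CC(C)(C)[Si](C)(C)Cl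
Why: Kinetic silylation selects the primary alcohol over the hindered secondary benzylic alcohol.

Step 11
Reactants: 19 benzylic alcohol
Product: 20 (1S,2S)-3-(tert-butyldimethylsilyloxy)-1-[4-(tert-butyldimethylsilyloxy)-3-methoxyphenyl]-2-{4-[3-(tert-butyldimethylsilyloxy)propyl]-2-methoxyphenoxy}propyl acetate
Conditions: Ac2O, pyridine, DMAP (cat.), CH2Cl2, 0 °C to rt
Reagents that add atoms: acetic anhydride, CC(=O)OC(C)=O
Why: DMAP-catalysed acetylation installs a storable benzylic leaving group under non-acidic conditions.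

Step 12
Reactants: 20 benzylic acetate
Product: 22 4-[(2R)-3-(tert-butyldimethylsilyloxy)-2-{4-[3-(tert-butyldimethylsilyloxy)propyl]-2-methoxyphenoxy}propylidene]-2-methoxycyclohexa-2,5-dien-1-one (E/Z mixture; dried CH2Cl2 solution used at once), via phenol acetate 21 (not isolated)
Conditions: TBAF (1.0 equiv), CH2Cl2–THF, −78 to −20 °C; cold aq NaHCO3 wash, MgSO4
Reagents that add atoms: none
Why: In this fluoride-triggered 1,6-elimination, a known entry to para-quinone methides, one equivalent of fluoride cleaves the aryl silyl ether much faster than the two primary alkyl silyl ethers and the phenolate of 21 expels the benzylic acetate; no acid forms that could strip the TBS ethers, the carbinol centre is erased and C1′ is untouched.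

Step 13
Reactants: 22 β-O-4 para-quinone methide, 4 (2R,3R)-aryl vinyl epoxide
Product: 25 (1S,3S,4S,5S)-3-[4-(tert-butyldimethylsilyloxy)-3-methoxyphenyl]-1-[(1S)-2-(tert-butyldimethylsilyloxy)-1-{4-[3-(tert-butyldimethylsilyloxy)propyl]-2-methoxyphenoxy}ethyl]-7-methoxy-4-vinyl-2-oxaspiro[4.5]deca-6,9-dien-8-one, via alkoxide π-allylpalladium zwitterion 23 (not isolated), via phenolate π-allylpalladium adduct 24 (not isolated)
Conditions: Pd2(dba)3·CHCl3 (5 mol %), dppe (11 mol %, premixed), 4 Å MS, CH2Cl2 (0.02 M), −20 °C to rt; 4 (1.5 equiv) added slowly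
Reagents that add atoms: none
Why: Pd(0) ionises the allylic C–O bond of 4 with inversion to zwitterion 23, whose benzylic alkoxide adds 1,6 to the exocyclic carbon of 22 (O2–C1) and aromatises the ring to phenolate 24, and the para carbon of 24 then attacks the allyl terminus next to C3 anti to palladium (C4–C5) and returns Pd(0). The closest known reaction type is the Pd-catalysed formal (3+2) spiroannulation of vinyl epoxides and vinylethylene carbonates with 2,6-di-tert-butyl δ-aryl para-quinone methides; 22 differs by its δ-alkyl group and its single ortho substituent, which should make it more electrophilic but less persistent. The tetrahydrofuran closes in a 5-exo mode that leaves the vinyl group outside the ring, in preference to 7-endo attack on the CH2 terminus. C3 is carried over from 4 because its C–O bond is never broken, C4 results from double inversion (net retention) at the allylic carbon of the trans-epoxide and is also the less strained 3,4-trans arrangement should the allyl faces exchange by π–σ–π, and C1 is set by oxygen addition to the A(1,3)-minimised conformer of 22 (C1′–H in the ring plane) on the face turned away from the bulky CH2OTBS group, which gives the threo C1/C1′ pair of the target. C5 is fixed only by which rotamer of the guaiacyl phenolate closes, and since the methoxy group lies far from the forming bond the substrate offers little bias, so the C5 epimers (and any C1 epimer) are expected to need chromatographic separation. The step needs ipso C-alkylation over O-alkylation, which the geometry of 24 secures because neither the phenolate oxygen nor its ortho carbon can reach the tethered allyl unit, while intermolecular O-allylation, β-hydride isomerisation of 23 and deprotonation of 22 at C1′ are countered by high dilution, low temperature, a chelating ligand that leaves no free phosphine and slow addition of 4.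

Step 14
Reactants: 25 C4-vinyl spirodienone
Product: 26 C4-(1,2-dihydroxyethyl) spirodienone (ring and side-chain centres as in 25, C4 now R by CIP; epimer mixture at the new carbinol carbon)
Conditions: OsO4 (3 mol %), NMO (1.2 equiv), acetone–H2O, 0 °C
Reagents that add atoms: N-methylmorpholine N-oxide, C[N+]1([O-])CCOCC1; water, O
Why: In this Upjohn dihydroxylation the electrophilic OsO4 should select the monosubstituted vinyl group over the two dienone alkenes, which are deactivated by the carbonyl and flanked by the quaternary C5; the new carbinol centre is lost in the next step.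

Step 15
Reactants: 26 diol
Product: 28 tris-TBS ether of the target with C4-CH2OH (1S,3S,4R,5S; side chain 1S), via C4 aldehyde 27 (not isolated)
Conditions: NaIO4 on SiO2, CH2Cl2, 0 °C, filter; then MeOH, NaBH4, −78 °C
Reagents that add atoms: none
Why: Malaprade glycol cleavage under neutral conditions is followed by low-temperature borohydride reduction, in which an aldehyde reacts faster than a cross-conjugated dienone; because 27 is not isolated, epimerisation at C4 and β-elimination of O2 are avoided.

Step 16
Reactants: 28 tris-TBS ether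
Product: 29 target, (1S,3S,4R,5S)-3-(4-hydroxy-3-methoxyphenyl)-1-{(1S)-2-hydroxy-1-[4-(3-hydroxypropyl)-2-methoxyphenoxy]ethyl}-4-(hydroxymethyl)-7-methoxy-2-oxaspiro[4.5]deca-6,9-dien-8-one
Conditions: TBAF–AcOH (1:1, excess), THF, 0 °C to rt
Reagents that add atoms: none
Why: Acetic acid-buffered fluoride desilylation removes all three TBS groups near neutrality, so the acid-labile spirodienone and the base-labile para-hydroxybenzyl ether at C3 should both survive and no stereocentre is touched.

## Compound list

1 | vanillin | COc1cc(C=O)ccc1O | starting material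
2 | 4-(tert-butyldimethylsilyloxy)-3-methoxybenzaldehyde | COc1cc(C=O)ccc1O[Si](C)(C)C(C)(C)C | intermediate
3 | (E)-1-[4-(TBSO)-3-methoxyphenyl]buta-1,3-diene | C=C/C=C/c1ccc(O[Si](C)(C)C(C)(C)C)c(OC)c1 | intermediate
4 | (2R,3R)-2-[4-(TBSO)-3-methoxyphenyl]-3-vinyloxirane | C=C[C@@H]1[C@@H](c2ccc(O[Si](C)(C)C(C)(C)C)c(OC)c2)O1 | intermediate
5 | eugenol | C=CCc1ccc(O)c(OC)c1 | starting material
6 | ethyl bromoacetate | CCOC(=O)CBr | starting material
7 | ethyl 2-(4-allyl-2-methoxyphenoxy)acetate | CCOC(=O)COc1ccc(CC=C)cc1OC | intermediate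
8 | B-alkyl-9-BBN adduct of 7 | CCOC(=O)COc1ccc(CCCB2C3CCCC2CCC3)cc1OC | intermediate (not isolated)
9 | ethyl 2-[4-(3-hydroxypropyl)-2-methoxyphenoxy]acetate | CCOC(=O)COc1ccc(CCCO)cc1OC | intermediate (not isolated)
10 | 2-[4-(3-hydroxypropyl)-2-methoxyphenoxy]acetic acid | OC(=O)COc1ccc(CCCO)cc1OC | intermediate
11 | TBS ester of 12 | COc1cc(CCCO[Si](C)(C)C(C)(C)C)ccc1OCC(=O)O[Si](C)(C)C(C)(C)C | intermediate (not isolated)
12 | 2-{4-[3-(TBSO)propyl]-2-methoxyphenoxy}acetic acid | COc1cc(CCCO[Si](C)(C)C(C)(C)C)ccc1OCC(=O)O | intermediate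
13 | (R)-4-benzyl-1,3-oxazolidin-2-one | O=C1N[C@H](Cc2ccccc2)CO1 | starting material
14 | mixed pivalic anhydride of 12 | COc1cc(CCCO[Si](C)(C)C(C)(C)C)ccc1OCC(=O)OC(=O)C(C)(C)C | intermediate (not isolated)
15 | (R)-4-benzyl-3-(aryloxyacetyl)oxazolidin-2-one | COc1cc(CCCO[Si](C)(C)C(C)(C)C)ccc1OCC(=O)N1[C@H](Cc2ccccc2)COC1=O | intermediate
16 | (Z)-dibutylboron enolate of 15 | CCCCB(CCCC)O/C(=C\Oc1ccc(CCCO[Si](C)(C)C(C)(C)C)cc1OC)N1[C@H](Cc2ccccc2)COC1=O | intermediate (not isolated)
17 | (4R,2′R,3′S) syn aldol adduct | O=C(N1[C@H](Cc2ccccc2)COC1=O)[C@H](Oc1ccc(CCCO[Si](C)(C)C(C)(C)C)cc1OC)[C@@H](O)c1ccc(O[Si](C)(C)C(C)(C)C)c(OC)c1 | intermediate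
18 | (1S,2S) threo 1,3-diol | OC[C@H](Oc1ccc(CCCO[Si](C)(C)C(C)(C)C)cc1OC)[C@@H](O)c1ccc(O[Si](C)(C)C(C)(C)C)c(OC)c1 | intermediate
19 | (1S,2S) γ-O-TBS benzylic alcohol | CC(C)(C)[Si](C)(C)OC[C@H](Oc1ccc(CCCO[Si](C)(C)C(C)(C)C)cc1OC)[C@@H](O)c1ccc(O[Si](C)(C)C(C)(C)C)c(OC)c1 | intermediate
20 | (1S,2S) benzylic acetate | CC(C)(C)[Si](C)(C)OC[C@H](Oc1ccc(CCCO[Si](C)(C)C(C)(C)C)cc1OC)[C@@H](OC(C)=O)c1ccc(O[Si](C)(C)C(C)(C)C)c(OC)c1 | intermediate
21 | phenol acetate (present as its phenolate) | CC(C)(C)[Si](C)(C)OC[C@H](Oc1ccc(CCCO[Si](C)(C)C(C)(C)C)cc1OC)[C@@H](OC(C)=O)c1ccc(O)c(OC)c1 | intermediate (not isolated)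
22 | (R)-β-O-4 para-quinone methide, E/Z mixture | COC1=CC(=C[C@H](CO[Si](C)(C)C(C)(C)C)Oc2ccc(CCCO[Si](C)(C)C(C)(C)C)cc2OC)C=CC1=O | intermediate
23 | alkoxide π-allylpalladium zwitterion (η1 form drawn, ligand omitted) | [O-][C@H](c1ccc(O[Si](C)(C)C(C)(C)C)c(OC)c1)/C=C/C[Pd+] | intermediate (not isolated)
24 | phenolate π-allylpalladium 1,6-adduct (η1 form drawn, ligand omitted) | COc1cc(ccc1[O-])[C@H](O[C@H](c1ccc(O[Si](C)(C)C(C)(C)C)c(OC)c1)/C=C/C[Pd+])[C@H](CO[Si](C)(C)C(C)(C)C)Oc1ccc(CCCO[Si](C)(C)C(C)(C)C)cc1OC | intermediate (not isolated)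
25 | (1S,3S,4S,5S,1′S) C4-vinyl spirodienone, tris-TBS | COC1=C[C@]2(C=CC1=O)[C@H](C=C)[C@@H](c1ccc(O[Si](C)(C)C(C)(C)C)c(OC)c1)O[C@@H]2[C@H](CO[Si](C)(C)C(C)(C)C)Oc1ccc(CCCO[Si](C)(C)C(C)(C)C)cc1OC | intermediate
26 | C4-(1,2-dihydroxyethyl) spirodienone, tris-TBS | COC1=C[C@]2(C=CC1=O)[C@H](C(O)CO)[C@@H](c1ccc(O[Si](C)(C)C(C)(C)C)c(OC)c1)O[C@@H]2[C@H](CO[Si](C)(C)C(C)(C)C)Oc1ccc(CCCO[Si](C)(C)C(C)(C)C)cc1OC | intermediate
27 | C4-formyl spirodienone, tris-TBS (no centre changed) | COC1=C[C@]2(C=CC1=O)[C@H](C=O)[C@@H](c1ccc(O[Si](C)(C)C(C)(C)C)c(OC)c1)O[C@@H]2[C@H](CO[Si](C)(C)C(C)(C)C)Oc1ccc(CCCO[Si](C)(C)C(C)(C)C)cc1OC | intermediate (not isolated)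
28 | tris-TBS ether of the target | COC1=C[C@]2(C=CC1=O)[C@H](CO)[C@@H](c1ccc(O[Si](C)(C)C(C)(C)C)c(OC)c1)O[C@@H]2[C@H](CO[Si](C)(C)C(C)(C)C)Oc1ccc(CCCO[Si](C)(C)C(C)(C)C)cc1OC | intermediate
29 | CNP0252711.1 | COC1=C[C@]2(C=CC1=O)[C@H](CO)[C@@H](c1ccc(O)c(OC)c1)O[C@@H]2[C@H](CO)Oc1ccc(CCCO)cc1OC | target

## Step count and risks

- **Total step count:** 16.
- **Longest linear sequence:** 13 steps (steps 4 to 16, from eugenol).

**Steps most likely to fail**

1. **Step 13.**
   - *What may go wrong:* weak facial discrimination in the oxygen addition (C1) and in the rotamer choice that fixes C5. The zwitterion may isomerise by β-hydride elimination before it is trapped. The alkoxide may abstract the C1′ proton of the quinone methide, which then tautomerises. Intermolecular O-allylation may compete.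
   - *Fallback (sets out from 4 and 22, returns at 25):* the cascade is split into two known reactions.
     - Pd(PPh3)4-catalysed 1,4-addition of acetic acid to 4 (THF, 0 °C) should give (2E,4S)-4-hydroxy-4-[4-(TBSO)-3-methoxyphenyl]but-2-en-1-yl acetate F1 with the carbinol centre untouched.
     - The potassium alkoxide of F1 (KHMDS, THF, −78 °C) is added 1,6 to 22 and the phenolate is quenched with acetic acid. This gives the phenolic benzyl ether F2, and the C1 epimers can be separated at this stage.
     - F2 is closed by the Pd-catalysed intramolecular ipso-Friedel–Crafts-type allylic dearomatisation of para-substituted phenols (Pd(dba)2, a chiral diaminocyclohexane-derived bisphosphine, Cs2CO3, CH2Cl2). Here the ligand rather than the substrate can bias C4 and C5.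

2. **Step 12.**
   - *What may go wrong:* tautomerisation of the quinone methide during its contact with soluble acetate and fluoride, partial loss of the primary silyl ethers, and addition of water during the wash.
   - *Fallback (sets out from 19, returns at 22):*
     - One equivalent of TBAF–AcOH at 0 °C removes only the aryl silyl ether and gives the stable phenolic benzylic alcohol F3.
     - Bromotrimethylsilane in CH2Cl2 at 0 °C for a few minutes converts F3 into the benzylic bromide F4.
     - Shaking the solution with cold saturated aqueous NaHCO3 eliminates HBr to 22. This is the classical procedure for lignin-model quinone methides, and the only base stays in a second phase.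

3. **Step 3.**
   - *What may go wrong:* hydrolytic opening of the electron-rich epoxide in the aqueous oxidation medium, competing attack on the terminal alkene, and erosion of enantiopurity by any (Z)-diene carried over from step 2.
   - *Fallback (sets out from 2, returns at 4):*
     - Wittig reaction of 2 with (triphenylphosphoranylidene)acetaldehyde gives (E)-3-[4-(TBSO)-3-methoxyphenyl]acrylaldehyde F5.
     - Iminium-catalysed asymmetric epoxidation with H2O2 follows, using the diarylprolinol silyl ether enantiomer that delivers the (2S,3R) product (expected to be the S catalyst). It gives (2S,3R)-3-[4-(TBSO)-3-methoxyphenyl]oxirane-2-carbaldehyde F6, in which the formyl group damps benzylic ionisation.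
     - Methylenation with Ph3P=CH2 (THF, −78 to 0 °C) forms the labile vinyl epoxide only in a final anhydrous, basic operation.

## Further compounds

F1 | step 13 | (2E,4S)-4-hydroxy-4-[4-(tert-butyldimethylsilyloxy)-3-methoxyphenyl]but-2-en-1-yl acetate | CC(=O)OC/C=C/[C@H](O)c1ccc(O[Si](C)(C)C(C)(C)C)c(OC)c1
F2 | step 13 | phenolic α-benzyl ether of the β-O-4 unit with F1 (C1, C1′ and C3 as in 25) | COc1cc(ccc1O)[C@H](O[C@H](c1ccc(O[Si](C)(C)C(C)(C)C)c(OC)c1)/C=C/COC(C)=O)[C@H](CO[Si](C)(C)C(C)(C)C)Oc1ccc(CCCO[Si](C)(C)C(C)(C)C)cc1OC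
F3 | step 12 | (1S,2S)-3-(tert-butyldimethylsilyloxy)-1-(4-hydroxy-3-methoxyphenyl)-2-{4-[3-(tert-butyldimethylsilyloxy)propyl]-2-methoxyphenoxy}propan-1-ol | CC(C)(C)[Si](C)(C)OC[C@H](Oc1ccc(CCCO[Si](C)(C)C(C)(C)C)cc1OC)[C@@H](O)c1ccc(O)c(OC)c1
F4 | step 12 | benzylic bromide of F3 (epimer mixture at the C–Br carbon) | CC(C)(C)[Si](C)(C)OC[C@H](Oc1ccc(CCCO[Si](C)(C)C(C)(C)C)cc1OC)C(Br)c1ccc(O)c(OC)c1
F5 | step 3 | (E)-3-[4-(tert-butyldimethylsilyloxy)-3-methoxyphenyl]acrylaldehyde | O=C/C=C/c1ccc(O[Si](C)(C)C(C)(C)C)c(OC)c1
F6 | step 3 | (2S,3R)-3-[4-(tert-butyldimethylsilyloxy)-3-methoxyphenyl]oxirane-2-carbaldehyde | O=C[C@@H]1[C@@H](c2ccc(O[Si](C)(C)C(C)(C)C)c(OC)c2)O1
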